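Every hindered diaryl ether is made by SNAr on a 2-fluoroisophthalaldehyde, and the two formyl groups that flank the new ether are then exchanged for hydroxyls. In rings C and C′ the hydroxyls at C2 and C6 sit ortho to the ether carbon C1; carried as formyl groups they activate the C1–F bond, and a single fourfold Baeyer–Villiger (Dakin-type) oxidation with formate methanolysis then creates all four C2–O and C6–O bonds. The precursor is the ring A–B core bearing two 2,6-diformyl-4-benzyloxyphenoxy rings; O4 carries benzyl rather than silyl because the SNAr liberates fluoride. The same SNAr/oxidation pair also builds ring B and attaches the ring D–E biaryls.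

Key step: step 11

Remark: the target has no stereocentre and no chiral axis, so no stereocontrol is needed. Ring letters: A = 3,5-dioxygenated phenoxy ring, B = central tetraoxygenated ring, C/C′ = the two 2,6-dihydroxy-4-aryloxyphenoxy rings, D–E/D′–E′ = the two hexaoxygenated biphenyls. Partly converted species of the multifold steps (mono-ethers, lower formates, partly methylated or demethylated compounds) and the phenolate salts present in the base-mediated steps are not numbered separately.

Step 1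
Reactants: 1 4-fluorophenol
Product: 2 (4-fluorophenoxy)triisopropylsilane
Conditions: TIPSCl, imidazole, DMF, rt
Reagents that add atoms: chlorotriisopropylsilane (TIPSCl), CC(C)[Si](Cl)(C(C)C)C(C)C
Why: Silylation of the phenol (silyl ether formation); the bulky silyl group later keeps the lithium base away from the positions next to oxygen.

Step 2
Reactants: 2 (4-fluorophenoxy)triisopropylsilane
Product: 4 2-fluoro-5-(triisopropylsilyloxy)benzaldehyde, via aryllithium 3 (not isolated)
Conditions: s-BuLi, TMEDA, THF, −78 °C; DMF, −78 to 0 °C; 1 M HCl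
Reagents that add atoms: N,N-dimethylformamide (DMF), CN(C)C=O
Why: Directed ortho-metalation: fluorine acidifies its ortho C–H while the bulky, poorly coordinating silyloxy group blocks lithiation next to oxygen, and the aryllithium (kept at −78 °C to avoid loss of LiF) is formylated by DMF.

Step 3
Reactants: 4 2-fluoro-5-(triisopropylsilyloxy)benzaldehyde
Product: 5 2-[2-fluoro-5-(triisopropylsilyloxy)phenyl]-1,3-dioxolane
Conditions: HOCH2CH2OH, p-TsOH (cat.), toluene, reflux (Dean–Stark)
Reagents that add atoms: ethylene glycol, OCCO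
Why: Acid-catalysed acetalisation with azeotropic removal of water masks the aldehyde against the second organolithium step, and the aryl silyl ether tolerates catalytic sulfonic acid.

Step 4
Reactants: 5 2-[2-fluoro-5-(triisopropylsilyloxy)phenyl]-1,3-dioxolane
Product: 8 2-fluoro-5-(triisopropylsilyloxy)isophthalaldehyde, via aryllithium 6 (not isolated), via acetal aldehyde 7 (not isolated)
Conditions: s-BuLi, TMEDA, THF, −78 °C; DMF; then 2 M HCl, THF, rt
Reagents that add atoms: N,N-dimethylformamide (DMF), CN(C)C=O; water, O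
Why: A second fluorine-directed ortho-metalation takes the only remaining C–H next to fluorine (the C–H between dioxolane and silyloxy is shielded by the silyl group), DMF formylates it, and aqueous acid hydrolyses the acetal without cleaving the aryl silyl ether.

Step 5
Reactants: 8 2-fluoro-5-(triisopropylsilyloxy)isophthalaldehyde
Product: 9 2-fluoro-5-hydroxyisophthalaldehyde
Conditions: TBAF, AcOH, THF, 0 °C
Reagents that add atoms: none
Why: Fluoride-mediated cleavage of the aryl silyl ether; the acetic acid buffer keeps the freed phenol protonated so that it should not attack the activated C–F bond of another molecule, and fluoride exchange at C–F is degenerate.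

Step 6
Reactants: 9 2-fluoro-5-hydroxyisophthalaldehyde
Product: 10 2-fluoro-5-methoxyisophthalaldehyde
Conditions: MeI (excess), K2CO3, DMF, 0 °C to rt
Reagents that add atoms: iodomethane (MeI), CI
Why: Williamson O-methylation of the acidic diformylphenol; its weakly nucleophilic phenolate should be trapped by excess MeI at low temperature faster than it can displace fluoride from another molecule.

Step 7
Reactants: 9 2-fluoro-5-hydroxyisophthalaldehyde
Product: 11 5-(benzyloxy)-2-fluoroisophthalaldehyde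
Conditions: BnBr (excess), K2CO3, DMF, 0 °C to rt
Reagents that add atoms: benzyl bromide (BnBr), BrCc1ccccc1
Why: Williamson O-benzylation of the same phenol gives the ring C building block, whose benzyl ether, unlike a silyl ether, is inert to the fluoride released in the SNAr of step 10.

Step 8
Reactants: 12 3,5-dimethoxyphenol; 10 2-fluoro-5-methoxyisophthalaldehyde
Product: 13 2-(3,5-dimethoxyphenoxy)-5-methoxyisophthalaldehyde
Conditions: K2CO3, DMF, rt
Reagents that add atoms: none
Why: SNAr: the fluoride lies ortho to two formyl groups, so the phenoxide of 12 should displace it at room temperature through a doubly stabilised Meisenheimer adduct.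

Step 9
Reactants: 13 2-(3,5-dimethoxyphenoxy)-5-methoxyisophthalaldehyde
Product: 15 2-(3,5-dimethoxyphenoxy)-5-methoxybenzene-1,3-diol, via diformate 14 (not isolated)
Conditions: mCPBA, CH2Cl2, rt; aq. Na2S2O3 wash; then K2CO3, MeOH, 0 °C
Reagents that add atoms: mCPBA (3-chloroperbenzoic acid), O=C(OO)c1cccc(Cl)c1
Why: Baeyer–Villiger (Dakin-type) oxidation in which the ortho aryloxy donor favours aryl migration, followed by formate methanolysis; the step also rehearses the key step on a single ring.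

Step 10
Reactants: 15 2-(3,5-dimethoxyphenoxy)-5-methoxybenzene-1,3-diol; 11 5-(benzyloxy)-2-fluoroisophthalaldehyde (2.2 equiv)
Product: 16 1,3-bis[4-(benzyloxy)-2,6-diformylphenoxy]-2-(3,5-dimethoxyphenoxy)-5-methoxybenzene
Conditions: Cs2CO3, DMF, rt to 40 °C
Reagents that add atoms: none
Why: Twofold SNAr of the ring B bisphenoxide on the doubly formyl-activated fluoride; the released fluoride cannot harm the benzyl ethers, and any aryloxide exchange at the activated rings is degenerate.

Step 11
Reactants: 16 1,3-bis[4-(benzyloxy)-2,6-diformylphenoxy]-2-(3,5-dimethoxyphenoxy)-5-methoxybenzene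
Product: 18 1,3-bis[4-(benzyloxy)-2,6-dihydroxyphenoxy]-2-(3,5-dimethoxyphenoxy)-5-methoxybenzene, via tetraformate 17 (not isolated)
Conditions: mCPBA (excess), CH2Cl2, rt to 40 °C; aq. Na2S2O3 wash; then K2CO3, MeOH, 0 °C, under argon
Reagents that add atoms: mCPBA (3-chloroperbenzoic acid), O=C(OO)c1cccc(Cl)c1
Why: Each formyl group adds the peracid to give a Criegee adduct in which the ring carbon (C2 or C6 of ring C or C′) migrates from carbon to the peroxide oxygen as 3-chlorobenzoate leaves, so the aldehyde becomes an aryl formate, and K2CO3/MeOH then passes the formyl group to methanol and leaves the phenol. This is the Baeyer–Villiger oxidation of ortho-aryloxybenzaldehydes (a Dakin-type formyl-to-hydroxyl exchange), run four times on one symmetric substrate. No ring is closed and no stereocentre is formed. The selectivity needed is aryl over hydride migration at all four formyl groups; the C1 ether oxygen ortho to each migrating carbon stabilises the electron-poor transition state, and each formyl group that becomes a formyloxy group removes an acceptor from its ring and eases the next migration. Methanolysis is started only after all four aldehydes are consumed, because a ring still carrying a formyl group would let methoxide cleave its C1 ether by SNAr; the benzyl and methyl ethers are inert to peracid and carbonate.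

Step 12
Reactants: 18 1,3-bis[4-(benzyloxy)-2,6-dihydroxyphenoxy]-2-(3,5-dimethoxyphenoxy)-5-methoxybenzene
Product: 19 1,3-bis[4-(benzyloxy)-2,6-dimethoxyphenoxy]-2-(3,5-dimethoxyphenoxy)-5-methoxybenzene
Conditions: MeI, K2CO3, DMF, rt
Reagents that add atoms: iodomethane (MeI), CI
Why: Williamson etherification caps the four C2/C6 hydroxyls so that only O4 of rings C and C′ will be nucleophilic in step 16.

Step 13
Reactants: 19 1,3-bis[4-(benzyloxy)-2,6-dimethoxyphenoxy]-2-(3,5-dimethoxyphenoxy)-5-methoxybenzene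
Product: 20 1,3-bis(4-hydroxy-2,6-dimethoxyphenoxy)-2-(3,5-dimethoxyphenoxy)-5-methoxybenzene
Conditions: H2 (1 atm), Pd/C (palladium on carbon), EtOAc–MeOH, rt
Reagents that add atoms: none
Why: Catalytic hydrogenolysis cleaves the two benzyl aryl ethers while methyl ethers and diaryl ethers are inert.

Step 14
Reactants: 10 2-fluoro-5-methoxyisophthalaldehyde
Product: 21 4-bromo-2-fluoro-5-methoxyisophthalaldehyde
Conditions: NBS (1.0 equiv), CF3CO2H, H2SO4 (cat.), rt
Reagents that add atoms: N-bromosuccinimide (NBS), O=C1CCC(=O)N1Br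
Why: Electrophilic aromatic bromination: the only free positions (C4 and C6, equivalent) are ortho to the methoxy group, the acid medium makes NBS reactive enough for the formyl-deactivated ring, and one equivalent should stop at the monobromide.

Step 15
Reactants: 21 4-bromo-2-fluoro-5-methoxyisophthalaldehyde; 22 2,4,6-trimethoxyphenylboronic acid
Product: 23 2-fluoro-5-methoxy-4-(2,4,6-trimethoxyphenyl)isophthalaldehyde
Conditions: Pd(OAc)2 (cat.), SPhos, CsF (anhydrous), 1,4-dioxane, 90 °C
Reagents that add atoms: none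
Why: Suzuki–Miyaura coupling with SPhos, a ligand suited to tetra-ortho-substituted biaryls; anhydrous CsF is the base so that the only nucleophile meeting the activated C–F bond is fluoride itself and protodeboronation of 22 is limited.

Step 16
Reactants: 20 1,3-bis(4-hydroxy-2,6-dimethoxyphenoxy)-2-(3,5-dimethoxyphenoxy)-5-methoxybenzene; 23 2-fluoro-5-methoxy-4-(2,4,6-trimethoxyphenyl)isophthalaldehyde (2.2 equiv)
Product: 24 1,3-bis{4-[2,6-diformyl-4-methoxy-3-(2,4,6-trimethoxyphenyl)phenoxy]-2,6-dimethoxyphenoxy}-2-(3,5-dimethoxyphenoxy)-5-methoxybenzene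
Conditions: K2CO3, DMF, rt to 50 °C
Reagents that add atoms: none
Why: Twofold SNAr of the unhindered ring C and C′ phenoxides on the fluoride flanked by two formyl groups, the same reaction type as steps 8 and 10.

Step 17
Reactants: 24 1,3-bis{4-[2,6-diformyl-4-methoxy-3-(2,4,6-trimethoxyphenyl)phenoxy]-2,6-dimethoxyphenoxy}-2-(3,5-dimethoxyphenoxy)-5-methoxybenzene
Product: 26 1,3-bis{4-[2,6-dihydroxy-4-methoxy-3-(2,4,6-trimethoxyphenyl)phenoxy]-2,6-dimethoxyphenoxy}-2-(3,5-dimethoxyphenoxy)-5-methoxybenzene, via tetraformate 25 (not isolated)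
Conditions: mCPBA (excess), CH2Cl2, rt to 40 °C; aq. Na2S2O3 wash; then K2CO3, MeOH, 0 °C, under argon
Reagents that add atoms: mCPBA (3-chloroperbenzoic acid), O=C(OO)c1cccc(Cl)c1
Why: Fourfold Baeyer–Villiger (Dakin-type) oxidation and formate methanolysis as in step 11; each migrating ring D carbon again has the ether oxygen ortho, and the formyl group next to ring E is twisted out of conjugation, which favours aryl migration.

Step 18
Reactants: 26 1,3-bis{4-[2,6-dihydroxy-4-methoxy-3-(2,4,6-trimethoxyphenyl)phenoxy]-2,6-dimethoxyphenoxy}-2-(3,5-dimethoxyphenoxy)-5-methoxybenzene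
Product: 27 5-{2,6-bis[2,6-dihydroxy-4-(2,2′,4,4′,6,6′-hexahydroxybiphenyl-3-yloxy)phenoxy]-4-hydroxyphenoxy}benzene-1,3-diol (CNP0227063.0)
Conditions: BBr3 (excess), CH2Cl2, −78 °C to rt; then H2O
Reagents that add atoms: none
Why: Lewis-acid O-demethylation of all fifteen aryl methyl ethers with BBr3 (bromide attacks the methyl group of the boron-complexed ether), which leaves diaryl ether and biaryl bonds intact.

Compound list
1 | 4-fluorophenol | Oc1ccc(F)cc1 | starting material
2 | (4-fluorophenoxy)triisopropylsilane | CC(C)[Si](Oc1ccc(F)cc1)(C(C)C)C(C)C | intermediate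
3 | [2-fluoro-5-(triisopropylsilyloxy)phenyl]lithium | [Li]c1cc(O[Si](C(C)C)(C(C)C)C(C)C)ccc1F | intermediate
4 | 2-fluoro-5-(triisopropylsilyloxy)benzaldehyde | O=Cc1cc(O[Si](C(C)C)(C(C)C)C(C)C)ccc1F | intermediate
5 | 2-[2-fluoro-5-(triisopropylsilyloxy)phenyl]-1,3-dioxolane | Fc1ccc(O[Si](C(C)C)(C(C)C)C(C)C)cc1C1OCCO1 | intermediate
6 | [3-(1,3-dioxolan-2-yl)-2-fluoro-5-(triisopropylsilyloxy)phenyl]lithium | [Li]c1cc(O[Si](C(C)C)(C(C)C)C(C)C)cc(C2OCCO2)c1F | intermediate
7 | 3-(1,3-dioxolan-2-yl)-2-fluoro-5-(triisopropylsilyloxy)benzaldehyde | O=Cc1cc(O[Si](C(C)C)(C(C)C)C(C)C)cc(C2OCCO2)c1F | intermediate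
8 | 2-fluoro-5-(triisopropylsilyloxy)isophthalaldehyde | O=Cc1cc(O[Si](C(C)C)(C(C)C)C(C)C)cc(C=O)c1F | intermediate
9 | 2-fluoro-5-hydroxyisophthalaldehyde | O=Cc1cc(O)cc(C=O)c1F | intermediate
10 | 2-fluoro-5-methoxyisophthalaldehyde | COc1cc(C=O)c(F)c(C=O)c1 | intermediate
11 | 5-(benzyloxy)-2-fluoroisophthalaldehyde | O=Cc1cc(OCc2ccccc2)cc(C=O)c1F | intermediate
12 | 3,5-dimethoxyphenol | COc1cc(O)cc(OC)c1 | starting material
13 | 2-(3,5-dimethoxyphenoxy)-5-methoxyisophthalaldehyde | COc1cc(OC)cc(Oc2c(C=O)cc(OC)cc2C=O)c1 | intermediate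
14 | 2-(3,5-dimethoxyphenoxy)-5-methoxy-1,3-phenylene diformate | COc1cc(OC)cc(Oc2c(OC=O)cc(OC)cc2OC=O)c1 | intermediate
15 | 2-(3,5-dimethoxyphenoxy)-5-methoxybenzene-1,3-diol | COc1cc(OC)cc(Oc2c(O)cc(OC)cc2O)c1 | intermediate
16 | 1,3-bis[4-(benzyloxy)-2,6-diformylphenoxy]-2-(3,5-dimethoxyphenoxy)-5-methoxybenzene | COc1cc(OC)cc(Oc2c(Oc3c(C=O)cc(OCc4ccccc4)cc3C=O)cc(OC)cc2Oc2c(C=O)cc(OCc3ccccc3)cc2C=O)c1 | intermediate
17 | 1,3-bis[4-(benzyloxy)-2,6-bis(formyloxy)phenoxy]-2-(3,5-dimethoxyphenoxy)-5-methoxybenzene | COc1cc(OC)cc(Oc2c(Oc3c(OC=O)cc(OCc4ccccc4)cc3OC=O)cc(OC)cc2Oc2c(OC=O)cc(OCc3ccccc3)cc2OC=O)c1 | intermediate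
18 | 1,3-bis[4-(benzyloxy)-2,6-dihydroxyphenoxy]-2-(3,5-dimethoxyphenoxy)-5-methoxybenzene | COc1cc(OC)cc(Oc2c(Oc3c(O)cc(OCc4ccccc4)cc3O)cc(OC)cc2Oc2c(O)cc(OCc3ccccc3)cc2O)c1 | intermediate
19 | 1,3-bis[4-(benzyloxy)-2,6-dimethoxyphenoxy]-2-(3,5-dimethoxyphenoxy)-5-methoxybenzene | COc1cc(OC)cc(Oc2c(Oc3c(OC)cc(OCc4ccccc4)cc3OC)cc(OC)cc2Oc2c(OC)cc(OCc3ccccc3)cc2OC)c1 | intermediate
20 | 1,3-bis(4-hydroxy-2,6-dimethoxyphenoxy)-2-(3,5-dimethoxyphenoxy)-5-methoxybenzene | COc1cc(OC)cc(Oc2c(Oc3c(OC)cc(O)cc3OC)cc(OC)cc2Oc2c(OC)cc(O)cc2OC)c1 | intermediate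
21 | 4-bromo-2-fluoro-5-methoxyisophthalaldehyde | COc1cc(C=O)c(F)c(C=O)c1Br | intermediate
22 | 2,4,6-trimethoxyphenylboronic acid | COc1cc(OC)c(B(O)O)c(OC)c1 | starting material
23 | 2-fluoro-5-methoxy-4-(2,4,6-trimethoxyphenyl)isophthalaldehyde | COc1cc(OC)c(-c2c(OC)cc(C=O)c(F)c2C=O)c(OC)c1 | intermediate
24 | 1,3-bis{4-[2,6-diformyl-4-methoxy-3-(2,4,6-trimethoxyphenyl)phenoxy]-2,6-dimethoxyphenoxy}-2-(3,5-dimethoxyphenoxy)-5-methoxybenzene | COc1cc(OC)cc(Oc2c(Oc3c(OC)cc(Oc4c(C=O)cc(OC)c(-c5c(OC)cc(OC)cc5OC)c4C=O)cc3OC)cc(OC)cc2Oc2c(OC)cc(Oc3c(C=O)cc(OC)c(-c4c(OC)cc(OC)cc4OC)c3C=O)cc2OC)c1 | intermediate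
25 | 1,3-bis{4-[2,6-bis(formyloxy)-4-methoxy-3-(2,4,6-trimethoxyphenyl)phenoxy]-2,6-dimethoxyphenoxy}-2-(3,5-dimethoxyphenoxy)-5-methoxybenzene | COc1cc(OC)cc(Oc2c(Oc3c(OC)cc(Oc4c(OC=O)cc(OC)c(-c5c(OC)cc(OC)cc5OC)c4OC=O)cc3OC)cc(OC)cc2Oc2c(OC)cc(Oc3c(OC=O)cc(OC)c(-c4c(OC)cc(OC)cc4OC)c3OC=O)cc2OC)c1 | intermediate
26 | 1,3-bis{4-[2,6-dihydroxy-4-methoxy-3-(2,4,6-trimethoxyphenyl)phenoxy]-2,6-dimethoxyphenoxy}-2-(3,5-dimethoxyphenoxy)-5-methoxybenzene | COc1cc(OC)cc(Oc2c(Oc3c(OC)cc(Oc4c(O)cc(OC)c(-c5c(OC)cc(OC)cc5OC)c4O)cc3OC)cc(OC)cc2Oc2c(OC)cc(Oc3c(O)cc(OC)c(-c4c(OC)cc(OC)cc4OC)c3O)cc2OC)c1 | intermediate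
27 | 5-{2,6-bis[2,6-dihydroxy-4-(2,2′,4,4′,6,6′-hexahydroxybiphenyl-3-yloxy)phenoxy]-4-hydroxyphenoxy}benzene-1,3-diol (CNP0227063.0) | Oc1cc(O)cc(Oc2c(Oc3c(O)cc(Oc4c(O)cc(O)c(-c5c(O)cc(O)cc5O)c4O)cc3O)cc(O)cc2Oc2c(O)cc(Oc3c(O)cc(O)c(-c4c(O)cc(O)cc4O)c3O)cc2O)c1 | target

Total step count: 18. Longest linear sequence: 15 steps (1, 2, 3, 4, 5, 6, 8, 9, 10, 11, 12, 13, 16, 17, 18).

Steps most likely to fail

Step 11. Hydride instead of aryl migration at one or more of the four formyl groups would give carboxylic acids, and the oxidation could stall at partly converted stages. Slow peracid attack on the electron-rich rings A and B is a further concern. The fallback sets out from 16 and replaces the hydride/aryl competition by a methyl/aryl competition. Fourfold addition of MeMgBr (THF, −78 °C) should give the tetrakis(1-hydroxyethyl) compound F1, a mixture of diastereomers whose configuration is of no consequence. Oxidation with Dess–Martin periodinane should give the tetra-acetyl compound F2. Baeyer–Villiger oxidation of aryl methyl ketones (mCPBA, CF3CO2H, CH2Cl2) reliably moves the aryl group in preference to methyl and should give the tetraacetate F3. K2CO3 in MeOH then cleaves the acetates, and the fallback comes back to the route at 18.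

Step 15. Protodeboronation of 22, slow transmetalation in the tetra-ortho-substituted coupling, and attack of adventitious hydroxide on the doubly activated C–F bond could each erode the coupling. The fallback sets out from 21 and masks the activating groups while changing the organometallic partner. Acetalisation (ethylene glycol, p-TsOH, toluene, reflux) should give 2,2′-(4-bromo-2-fluoro-5-methoxy-1,3-phenylene)bis(1,3-dioxolane) F4. Commercial 1,3,5-trimethoxybenzene is lithiated between two methoxy groups (n-BuLi, THF, 0 °C) to 2,4,6-trimethoxyphenyllithium F5 and transmetalated with ZnCl2 to chloro(2,4,6-trimethoxyphenyl)zinc F6. Base-free Negishi coupling of F4 with F6 (Pd2(dba)3, RuPhos, THF–NMP, 70 °C) should give the biaryl bis(dioxolane) F7. Aqueous HCl in THF then frees both aldehydes, and the fallback comes back at 23.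

Step 18. Incomplete cleavage of the hindered methyl ethers and loss of the air-sensitive nonadecaphenol during isolation are the concerns. The fallback sets out from 26 and combines a push–pull dealkylation with isolation as a stable derivative. Cleavage with AlCl3 and EtSH in CH2Cl2 is followed by acetylation of the crude polyphenol (Ac2O, pyridine, DMAP) to the nonadecaacetate F8. F8 can be purified on silica, and partly methylated material can be separated and resubmitted. Deacetylation with HCl in degassed MeOH then comes back at 27.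

Further compounds
F1 | step 11 | 1,3-bis[4-(benzyloxy)-2,6-bis(1-hydroxyethyl)phenoxy]-2-(3,5-dimethoxyphenoxy)-5-methoxybenzene (diastereomer mixture, stereocentres not controlled) | COc1cc(OC)cc(Oc2c(Oc3c(C(C)O)cc(OCc4ccccc4)cc3C(C)O)cc(OC)cc2Oc2c(C(C)O)cc(OCc3ccccc3)cc2C(C)O)c1
F2 | step 11 | 1,3-bis[2,6-diacetyl-4-(benzyloxy)phenoxy]-2-(3,5-dimethoxyphenoxy)-5-methoxybenzene | COc1cc(OC)cc(Oc2c(Oc3c(C(C)=O)cc(OCc4ccccc4)cc3C(C)=O)cc(OC)cc2Oc2c(C(C)=O)cc(OCc3ccccc3)cc2C(C)=O)c1
F3 | step 11 | 1,3-bis[2,6-diacetoxy-4-(benzyloxy)phenoxy]-2-(3,5-dimethoxyphenoxy)-5-methoxybenzene | COc1cc(OC)cc(Oc2c(Oc3c(OC(C)=O)cc(OCc4ccccc4)cc3OC(C)=O)cc(OC)cc2Oc2c(OC(C)=O)cc(OCc3ccccc3)cc2OC(C)=O)c1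
F4 | step 15 | 2,2′-(4-bromo-2-fluoro-5-methoxy-1,3-phenylene)bis(1,3-dioxolane) | COc1cc(C2OCCO2)c(F)c(C2OCCO2)c1Br
F5 | step 15 | 2,4,6-trimethoxyphenyllithium | COc1cc(OC)c([Li])c(OC)c1
F6 | step 15 | chloro(2,4,6-trimethoxyphenyl)zinc | COc1cc(OC)c([Zn]Cl)c(OC)c1
F7 | step 15 | 2,2′-[2-fluoro-5-methoxy-4-(2,4,6-trimethoxyphenyl)-1,3-phenylene]bis(1,3-dioxolane) | COc1cc(OC)c(-c2c(OC)cc(C3OCCO3)c(F)c2C2OCCO2)c(OC)c1
F8 | step 18 | nonadecaacetate of 27 (all nineteen hydroxyls acetylated) | CC(=O)Oc1cc(OC(C)=O)cc(Oc2c(Oc3c(OC(C)=O)cc(Oc4c(OC(C)=O)cc(OC(C)=O)c(-c5c(OC(C)=O)cc(OC(C)=O)cc5OC(C)=O)c4OC(C)=O)cc3OC(C)=O)cc(OC(C)=O)cc2Oc2c(OC(C)=O)cc(Oc3c(OC(C)=O)cc(OC(C)=O)c(-c4c(OC(C)=O)cc(OC(C)=O)cc4OC(C)=O)c3OC(C)=O)cc2OC(C)=O)c1
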